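**Assumptions.** The SMILES decodes to (5Z)-4-(3-bromo-4-hydroxyphenyl)-5-(3-bromo-4-hydroxybenzylidene)-3-[(S)-(3,5-dibromo-4-methoxyphenyl)(hydroxy)methyl]furan-2(5H)-one. In step 1 the ProPhenol antipode that gives the (S)-alcohol is used (both are commercial); I have not confirmed which antipode that is, so the sense must be checked on the first adduct (Mosher ester). TBS = tert-butyldimethylsilyl.

## Retrosynthetic overview

1. Target ⇐ its tris-TBS ether (global desilylation last).
2. The butenolide, the only ring formed and formed last, ⇐ a symmetric 1,3-diarylacetone plus an (S)-β-silyloxy-α-keto ester. A Ti-aldol then acid cyclodehydration makes C3=C4 and the O1–C2 lactone bond; one benzyl arm of the ketone becomes C4–aryl, the other the exocyclic (Z)-benzylidene.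
3. Keto ester ⇐ DMDO oxidation of a silylated α-diazo-β-hydroxy ester ⇐ catalytic asymmetric aldol of ethyl diazoacetate with 3,5-dibromo-4-methoxybenzaldehyde (sets the only stereocentre).
4. Symmetric ketone ⇐ DCC/DMAP decarboxylative self-condensation of the O-TBS arylacetic acid ⇐ mono-bromination of 4-hydroxyphenylacetic acid.

## Route

**Step 1**
Reactants: **1** 3,5-dibromo-4-methoxybenzaldehyde; **2** ethyl diazoacetate
Product: **3** ethyl (3S)-2-diazo-3-(3,5-dibromo-4-methoxyphenyl)-3-hydroxypropanoate
Conditions: Bu2Mg (10 mol%), ProPhenol (5 mol%, antipode giving S), cis-1,2-cyclopentanediol (5 mol%), THF, −20 °C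
Reagents that add atoms: none (all heavy atoms come from 1 and 2)
Why: Direct catalytic asymmetric aldol addition of the diazoacetate C–H to an aryl aldehyde; the dinuclear Mg–ProPhenol pocket selects the aldehyde face and sets the (S)-carbinol, the only stereocentre of the target.

**Step 2**
Reactants: **3**
Product: **4** ethyl (3S)-3-[(tert-butyldimethylsilyl)oxy]-2-diazo-3-(3,5-dibromo-4-methoxyphenyl)propanoate
Conditions: TBSCl, imidazole, DMF, rt
Reagents that add atoms: TBSCl, CC(C)(C)[Si](C)(C)Cl
Why: Standard O-silylation under mild base that the diazo ester tolerates; the free OH must be masked because later it would cyclise onto the C5 ketone and dehydrate to a furan.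

**Step 3**
Reactants: **4**
Product: **5** ethyl (3S)-3-[(tert-butyldimethylsilyl)oxy]-3-(3,5-dibromo-4-methoxyphenyl)-2-oxopropanoate
Conditions: DMDO, acetone, 0 °C; dry azeotropically and use at once
Reagents that add atoms: dimethyldioxirane, CC1(C)OO1
Why: Neutral oxygen-atom transfer to the diazo carbon with loss of N2 gives the α-keto ester; no acid or base is present, so the benzylic α-silyloxy centre is not epimerised.

**Step 4**
Reactants: **6** 4-hydroxyphenylacetic acid
Product: **7** 3-bromo-4-hydroxyphenylacetic acid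
Conditions: Br2 (1.0 equiv), AcOH, 15 °C
Reagents that add atoms: bromine, BrBr
Why: Electrophilic aromatic bromination ortho to the phenol (para blocked); one equivalent gives the mono-bromide, and the dibromide is removed by recrystallisation.

**Step 5**
Reactants: **7**
Product: **8** 2-[3-bromo-4-(tert-butyldimethylsilyloxy)phenyl]acetic acid
Conditions: TBSCl (2.2 equiv), imidazole, DMF, rt; then AcOH/THF/H2O, rt
Reagents that add atoms: TBSCl, CC(C)(C)[Si](C)(C)Cl
Why: Bis-silylation followed by selective hydrolysis of the labile silyl ester leaves the aryl silyl ether, masking the phenol for the DCC and Ti steps.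

**Step 6**
Reactants: **8** (2 equiv)
Product: **9** 1,3-bis[3-bromo-4-(tert-butyldimethylsilyloxy)phenyl]propan-2-one
Conditions: DCC (1.0 equiv), DMAP (0.25 equiv), CH2Cl2, rt
Reagents that add atoms: none
Why: DCC/DMAP decarboxylative self-condensation of an arylacetic acid (C-acylation of the activated acid, then loss of CO2), the standard route to symmetric 1,3-diarylacetones; aryl bromides and silyl ethers are inert.

**Step 7 (key step, part 1)**
Reactants: **9** (1.3 equiv); **5** (1.0 equiv)
Product: **10** ethyl 3,5-bis[3-bromo-4-(TBSO)phenyl]-2-[(S)-(TBSO)(3,5-dibromo-4-methoxyphenyl)methyl]-2-hydroxy-4-oxopentanoate (diastereomer mixture at C2/C3)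
Conditions: TiCl4 (1.3 equiv), Bu3N (1.5 equiv), CH2Cl2, −78 °C, 30 min; then 5, −78 °C; cold aq. NH4Cl quench
Reagents that add atoms: none
Why: Ti-mediated direct crossed aldol: the weakly basic Ti enolate of the symmetric ketone (either arm is equivalent) adds to the chelated α-keto carbonyl of 5, breaking the symmetry while the (S)-centre is carried through. The two new centres are destroyed in step 8, and the cold quench prevents Ti-Dieckmann closure.

**Step 8 (key step, part 2)**
Reactants: **10**
Product: **11** (5Z)-4-[3-bromo-4-(TBSO)phenyl]-5-[3-bromo-4-(TBSO)benzylidene]-3-[(S)-(TBSO)(3,5-dibromo-4-methoxyphenyl)methyl]furan-2(5H)-one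
Conditions: TsOH (anhydrous, 20 mol%), PhMe, 70 °C, 4 Å MS
Reagents that add atoms: none
Why: Acid-catalysed aldol dehydration (C3=C4) and enol-lactonisation of the C5 ketone onto the ester (loss of EtOH) give the conjugated 5-ylidene butenolide. The Z-benzylidene (aryl anti to the C4 aryl) is the thermodynamic isomer, acid favours O-acylation over C-acylation to a cyclopentenedione, and the silylated (S)-centre is not involved.

**Step 9**
Reactants: **11**
Product: **12** target, (5Z)-4-(3-bromo-4-hydroxyphenyl)-5-(3-bromo-4-hydroxybenzylidene)-3-[(S)-(3,5-dibromo-4-methoxyphenyl)(hydroxy)methyl]furan-2(5H)-one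
Conditions: TBAF/AcOH (1:1, 4 equiv), THF, 0 °C to rt
Reagents that add atoms: none
Why: Buffered fluoride cleaves the two aryl and one secondary alkyl silyl ethers without generating alkoxide or phenoxide that could open the lactone or deprotonate the carbinol C–H, so the Z-alkene and (S)-centre are retained.

## Compound list

1 | 3,5-dibromo-4-methoxybenzaldehyde | COc1c(Br)cc(C=O)cc1Br | starting material
2 | ethyl diazoacetate | CCOC(=O)C=[N+]=[N-] | starting material
3 | ethyl (3S)-2-diazo-3-(3,5-dibromo-4-methoxyphenyl)-3-hydroxypropanoate | COc1c(Br)cc([C@H](O)C(=[N+]=[N-])C(=O)OCC)cc1Br | intermediate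
4 | ethyl (3S)-3-(TBSO)-2-diazo-3-(3,5-dibromo-4-methoxyphenyl)propanoate | COc1c(Br)cc([C@H](O[Si](C)(C)C(C)(C)C)C(=[N+]=[N-])C(=O)OCC)cc1Br | intermediate
5 | ethyl (3S)-3-(TBSO)-3-(3,5-dibromo-4-methoxyphenyl)-2-oxopropanoate | COc1c(Br)cc([C@H](O[Si](C)(C)C(C)(C)C)C(=O)C(=O)OCC)cc1Br | intermediate
6 | 4-hydroxyphenylacetic acid | OC(=O)Cc1ccc(O)cc1 | starting material
7 | 3-bromo-4-hydroxyphenylacetic acid | OC(=O)Cc1ccc(O)c(Br)c1 | intermediate
8 | 2-[3-bromo-4-(TBSO)phenyl]acetic acid | OC(=O)Cc1ccc(O[Si](C)(C)C(C)(C)C)c(Br)c1 | intermediate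
9 | 1,3-bis[3-bromo-4-(TBSO)phenyl]propan-2-one | O=C(Cc1ccc(O[Si](C)(C)C(C)(C)C)c(Br)c1)Cc1ccc(O[Si](C)(C)C(C)(C)C)c(Br)c1 | intermediate
10 | ethyl 3,5-bis[3-bromo-4-(TBSO)phenyl]-2-[(S)-(TBSO)(3,5-dibromo-4-methoxyphenyl)methyl]-2-hydroxy-4-oxopentanoate (diastereomer mixture) | COc1c(Br)cc([C@H](O[Si](C)(C)C(C)(C)C)C(O)(C(=O)OCC)C(c2ccc(O[Si](C)(C)C(C)(C)C)c(Br)c2)C(=O)Cc2ccc(O[Si](C)(C)C(C)(C)C)c(Br)c2)cc1Br | intermediate
11 | (5Z)-4-[3-bromo-4-(TBSO)phenyl]-5-[3-bromo-4-(TBSO)benzylidene]-3-[(S)-(TBSO)(3,5-dibromo-4-methoxyphenyl)methyl]furan-2(5H)-one | COc1c(Br)cc([C@H](O[Si](C)(C)C(C)(C)C)C2=C(c3ccc(O[Si](C)(C)C(C)(C)C)c(Br)c3)/C(=C/c3ccc(O[Si](C)(C)C(C)(C)C)c(Br)c3)OC2=O)cc1Br | intermediate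
12 | (5Z)-4-(3-bromo-4-hydroxyphenyl)-5-(3-bromo-4-hydroxybenzylidene)-3-[(S)-(3,5-dibromo-4-methoxyphenyl)(hydroxy)methyl]furan-2(5H)-one | COc1c(Br)cc([C@H](O)C2=C(c3ccc(O)c(Br)c3)/C(=C/c3ccc(O)c(Br)c3)OC2=O)cc1Br | target

## Summary

**Total steps:** 9.
**Longest linear sequence:** 6 (steps 1, 2, 3, 7, 8, 9; the ketone branch 4, 5, 6, 7, 8, 9 is also 6).

**Three steps most likely to fail, with fallbacks**

- **Step 7 (Ti aldol onto the hindered, epimerisable keto ester).** Risks are proton transfer that racemises 5, low conversion from congestion, and retro-aldol. Fallback: carry the ketone oxidation level instead. Condense 9 with the achiral vicinal tricarbonyl ethyl 3-(3,5-dibromo-4-methoxyphenyl)-2,3-dioxopropanoate to give the 3-aroyl butenolide, then set the carbinol last by CBS (or Ru–TsDPEN transfer) reduction.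
- **Step 8 (acid cyclodehydration).** Risks are premature loss of the carbinol silyl group (giving a furan), incomplete enol-lactonisation of the ethyl ester, and ionisation of the allylic/benzylic C–O. Fallback: run step 1 with tert-butyl diazoacetate so that TFA unmasks the acid after the aldol; the acid closes to the 5-benzyl-5-hydroxybutenolide, which is then dehydrated without acid (MsCl/Et3N) to the Z-ylidene.
- **Step 1 (ee and absolute sense on this aldehyde).** The whole route depends on it and the sense is assumed. Fallback: make the Morita–Baylis–Hillman adduct of 1 with an acrylate, obtain the (S)-alcohol by lipase kinetic resolution, silylate, and ozonise (Me2S work-up) to reach the methyl analogue of 5 without diazo chemistry.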